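The synthesis rests on cutting the C5–CH2 bond of the 1,2-dioxolane (O1, O2, C3, C4, C5). This leads back to a bridged peroxyketal in which the future acetic acid arm on C3 is tied to C5 as an OCH2CH2 bridge. The feature exploited is that C3 and C5 are look-alike quaternary carbons (CH3 plus CH2 arm, arms trans) placed 1,3 across C4, which cannot bias one another without a tether. In one operation the key step converts an enantioenriched 2-methyl-2-(2-oxopropyl)oxetane and H2O2 into a 2,6,7-trioxabicyclo[3.2.1]octane, forming both peroxide C–O bonds, the dioxolane and the oxane bridge. Invertive allylation, cross metathesis and Julia–Kocienski olefination then build the trienyl chain.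

Key step: step 6

Assumption: the enantiomeric purity set in step 2 is taken to persist, because every later stereochemical event is either stereospecific (step 6) or relayed from C3 (step 7). Compounds 8, 10 and 13 are volatile, and ethereal H2O2 is handled on small scale behind a shield.

Step 1
Reactants: 1 but-2-yn-1-ol; 2 3-chloro-2-methylprop-1-ene
Product: 4 (2Z)-3,5-dimethylhexa-2,5-dien-1-ol, via cyclic sodium alkenylaluminate 3 (not isolated)
Conditions: NaAlH2(OCH2CH2OCH3)2 (1.2 equiv), THF, 0 °C to rt; then CuCl (10 mol %), 2 (1.5 equiv), 0 °C to rt; aqueous work-up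
Reagents that add atoms: none
Why: Hydroxyl-directed trans-hydroalumination of a propargylic alcohol puts aluminium on C3 inside a five-membered O–Al chelate, and the known CuCl-catalysed allylation of such alkenylaluminates replaces the C–Al bond with retention, so the methallyl group should end cis to CH2OH (Z), while direct and allylic attack on the symmetrical methallyl unit give the same product.

Step 2
Reactants: 4 (2Z)-3,5-dimethylhexa-2,5-dien-1-ol
Product: 5 [(2S,3R)-3-methyl-3-(2-methylprop-2-en-1-yl)oxiran-2-yl]methanol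
Conditions: Ti(OCH(CH3)2)4 (20 mol %), L-(+)-diethyl tartrate (24 mol %), t-BuOOH (2 equiv, anhydrous, decane), 4 Å molecular sieves, CH2Cl2, −20 °C
Reagents that add atoms: tert-butyl hydroperoxide CC(C)(C)OO
Why: Katsuki–Sharpless asymmetric epoxidation acts only on the titanium-bound allylic alcohol alkene, leaves the remote 1,1-disubstituted alkene alone, and with the L-(+)-tartrate should set both new centres as 2S,3R by syn oxygen transfer to one face of the Z alkene, as established for nerol-type substrates.

Step 3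
Reactants: 5 [(2S,3R)-3-methyl-3-(2-methylprop-2-en-1-yl)oxiran-2-yl]methanol
Product: 6 (3R)-3,5-dimethylhex-5-ene-1,3-diol
Conditions: NaAlH2(OCH2CH2OCH3)2 (1.5 equiv), THF, 0 °C to rt; aqueous work-up
Reagents that add atoms: none
Why: Regioselective hydride opening of a 2,3-epoxy alcohol, in which the aluminium alkoxide formed at O1 delivers hydride internally to C2, the only unhindered epoxide carbon, so the C3–O bond keeps its configuration and C2 ceases to be stereogenic.

Step 4
Reactants: 6 (3R)-3,5-dimethylhex-5-ene-1,3-diol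
Product: 8 (2R)-2-methyl-2-(2-methylprop-2-en-1-yl)oxetane, via primary monotosylate 7 (not isolated)
Conditions: KOC(CH3)3 (1.05 equiv), THF, 0 °C; 4-CH3C6H4SO2Cl (1.0 equiv), 0 °C; then KOC(CH3)3 (1.2 equiv), 0 °C to rt
Reagents that add atoms: none
Why: One-pot monosulfonylation and Williamson-type 4-exo-tet closure, in which the primary alkoxide is tosylated far faster than the tertiary one and the tertiary alkoxide then displaces the primary tosylate, so no bond at the stereocentre is touched.

Step 5
Reactants: 8 (2R)-2-methyl-2-(2-methylprop-2-en-1-yl)oxetane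
Product: 10 1-[(2S)-2-methyloxetan-2-yl]propan-2-one, via secondary ozonide 9 (not isolated)
Conditions: O3, CH2Cl2, solid NaHCO3, −78 °C; then (CH3)2S, −78 °C to rt
Reagents that add atoms: ozone [O-][O+]=O
Why: Criegee ozonolysis of the only alkene with reductive work-up, run buffered and free of strong base so that the oxetane neither opens nor eliminates; the descriptor changes from R to S only because the side chain gains priority.

Step 6
Reactants: 10 1-[(2S)-2-methyloxetan-2-yl]propan-2-one
Product: 13 (1R,5R)-1,5-dimethyl-2,6,7-trioxabicyclo[3.2.1]octane, via 1,2-dioxolan-3-ol 11 (not isolated), via peroxycarbenium triflate 12 (not isolated)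
Conditions: anhydrous H2O2 in Et2O (10 equiv), Me3SiOSO2CF3 (15 mol %), Et2O, −78 to 0 °C; Et3N quench, water wash
Reagents that add atoms: hydrogen peroxide OO
Why: Proposed new method: H2O2 adds reversibly to the ketone of 10 and the outer oxygen of the perhydrate attacks the acid-activated oxetane at its quaternary carbon from the rear, or H2O2 opens the oxetane first and the tertiary hydroperoxide then adds to the ketone; both orders meet at 1,2-dioxolan-3-ol 11, whose hemiketal ionises to 12 and is captured by the 2-hydroxyethyl arm just released. The closest known reaction types are the Lewis-acid-promoted invertive opening of enantioenriched 2,2-disubstituted oxetanes by H2O2 and the cyclisation of 3-hydroperoxy ketones to 1,2-dioxolan-3-ols, which have not been merged on a keto-oxetane or followed by bridging ketalisation in the same flask. The 1,2-dioxolane closes 5-exo-tet (perhydrate on oxetane) or 5-exo-trig (hydroperoxide on ketone), and the oxane bridge closes 6-exo-trig on the C=O+ carbon of 12. C5 of 13 is set by SN2-type inversion of the epoxidation-derived oxetane carbon, and C1 is set by geometry, because the hemiketal centre epimerises through 12 and the three-atom bridge can only span the cis face. The step needs substitution with inversion to outrun ionisation of the tertiary C–O bond and beta-elimination to an enone. Ring strain, the 1,3 spacing of ketone and oxetane that makes peroxide delivery intramolecular, an alpha-effect nucleophile in large excess and low temperature should secure this, and the unstrained frontalin-like [3.2.1] ketal is the thermodynamic sink.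

Step 7
Reactants: 13 (1R,5R)-1,5-dimethyl-2,6,7-trioxabicyclo[3.2.1]octane; 14 allyltrimethylsilane
Product: 16 2-[(3R,5R)-3,5-dimethyl-5-(prop-2-en-1-yl)-1,2-dioxolan-3-yl]ethan-1-ol, via titanate-tethered peroxycarbenium ion 15 (not isolated)
Conditions: 14 (3 equiv), TiCl4 (1.1 equiv), CH2Cl2, −78 °C; then H2O
Reagents that add atoms: none
Why: Hosomi–Sakurai-type substitution known for 3-alkoxy-1,2-dioxolanes, in which TiCl4 binds the more basic bridging ether oxygen and ionises the C1–O2 bond, the alkoxytitanate stays over the face it left (contact ion pair, possibly chelated to the neighbouring peroxide oxygen), and the allylsilane should therefore add to the opposite face of 15, as in invertive TiCl4 openings of bicyclic acetals, setting C5 as R with allyl trans to the hydroxyethyl arm.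

Step 8
Reactants: 17 8-bromooct-1-ene; 18 1-phenyl-1H-tetrazole-5-thiol
Product: 19 5-(oct-7-en-1-ylsulfanyl)-1-phenyl-1H-tetrazole
Conditions: K2CO3 (1.2 equiv), acetone, rt
Reagents that add atoms: none
Why: SN2 S-alkylation of a soft thiolate at an unhindered primary bromide.

Step 9
Reactants: 19 5-(oct-7-en-1-ylsulfanyl)-1-phenyl-1H-tetrazole
Product: 21 5-(oct-7-en-1-ylsulfonyl)-1-phenyl-1H-tetrazole, via sulfoxide 20 (not isolated)
Conditions: 30% aq H2O2 (6 equiv), (NH4)6Mo7O24·4H2O (10 mol %), EtOH, 0 °C to rt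
Reagents that add atoms: hydrogen peroxide OO
Why: Molybdate-catalysed peroxide oxidation of sulfide to sulfone, which is electrophilic enough for sulfur but leaves an unactivated terminal alkene alone, unlike a peracid.

Step 10
Reactants: 16 2-[(3R,5R)-3,5-dimethyl-5-(prop-2-en-1-yl)-1,2-dioxolan-3-yl]ethan-1-ol; 21 5-(oct-7-en-1-ylsulfonyl)-1-phenyl-1H-tetrazole
Product: 22 2-[(3R,5R)-3,5-dimethyl-5-{9-[(1-phenyl-1H-tetrazol-5-yl)sulfonyl]non-2-en-1-yl}-1,2-dioxolan-3-yl]ethan-1-ol (E/Z mixture)
Conditions: 21 (3 equiv), second-generation Grubbs catalyst RuCl2(=CHPh)(PCy3)(H2IMes) (5 mol %), 1,4-benzoquinone (10 mol %), CH2Cl2, 40 °C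
Reagents that add atoms: none
Why: Olefin cross metathesis of two terminal alkenes, driven by loss of ethene and biased by an excess of the cheap partner 21, whose homodimer is itself a competent partner; fully substituted dialkyl peroxides, free alcohols and sulfones are tolerated by this carbene, benzoquinone suppresses chain-walking that would alter the chain length, and the alkene geometry is irrelevant.

Step 11
Reactants: 22 cross-metathesis product (E/Z mixture)
Product: 23 2-[(3R,5R)-3,5-dimethyl-5-{9-[(1-phenyl-1H-tetrazol-5-yl)sulfonyl]nonyl}-1,2-dioxolan-3-yl]ethan-1-ol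
Conditions: 2-nitrobenzenesulfonyl hydrazide (excess, in portions), Et3N, CH2Cl2, rt
Reagents that add atoms: none
Why: Diimide reduction, a concerted syn transfer of two hydrogens to the nonpolar C=C bond that leaves the O–O bond, sulfone and tetrazole intact where catalytic hydrogenation would cleave the peroxide.

Step 12
Reactants: 23 saturated sulfone alcohol
Product: 25 2-[(3S,5R)-3,5-dimethyl-5-{9-[(1-phenyl-1H-tetrazol-5-yl)sulfonyl]nonyl}-1,2-dioxolan-3-yl]acetic acid, via aldehyde 24 (not isolated)
Conditions: 2,2,6,6-tetramethylpiperidin-1-oxyl (20 mol %), PhI(OAc)2 (2.5 equiv), CH3CN/pH 7 aqueous buffer, rt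
Reagents that add atoms: water O
Why: Oxoammonium-catalysed oxidation with PhI(OAc)2 as terminal oxidant takes the primary alcohol through 24 and its hydrate to the acid at near-neutral pH, which should keep the beta-peroxy aldehyde from eliminating; the C3 descriptor becomes S by priority change only.

Step 13
Reactants: 25 sulfone acid
Product: 26 methyl 2-[(3S,5R)-3,5-dimethyl-5-{9-[(1-phenyl-1H-tetrazol-5-yl)sulfonyl]nonyl}-1,2-dioxolan-3-yl]acetate
Conditions: (CH3)3SiCHN2, toluene/CH3OH, 0 °C
Reagents that add atoms: trimethylsilyldiazomethane C[Si](C)(C)C=[N+]=[N-]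
Why: Esterification of a carboxylic acid with a diazoalkane under non-basic conditions, the methanol co-solvent taking up the silyl group.

Step 14
Reactants: 26 sulfone methyl ester; 27 (2E,4E)-hepta-2,4-dienal
Product: 29 methyl 2-[(3S,5R)-5-[(9E,11E,13E)-hexadeca-9,11,13-trien-1-yl]-3,5-dimethyl-1,2-dioxolan-3-yl]acetate, via potassium sulfonyl carbanion 28 (not isolated)
Conditions: KN(Si(CH3)3)2 (1.0 equiv), 1,2-dimethoxyethane, −55 °C, short ageing; then 27 (1.3 equiv), −55 °C to rt; aqueous work-up
Reagents that add atoms: none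
Why: Julia–Kocienski olefination, in which the proton next to the tetrazolyl sulfone is several pKa units more acidic than that next to the ester, so one equivalent of base at low temperature should give 28 selectively, and addition to the enal, Smiles rearrangement and anti elimination under the potassium/1,2-dimethoxyethane regime should give the new alkene E while the two E alkenes of 27 are carried over.

Step 15
Reactants: 29 methyl ester of the target
Product: 31 2-[(3S,5R)-5-[(9E,11E,13E)-hexadeca-9,11,13-trien-1-yl]-3,5-dimethyl-1,2-dioxolan-3-yl]acetic acid (CNP0181055.3), via lithium carboxylate 30 (not isolated)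
Conditions: LiOH (3 equiv), THF/H2O, 0 °C to rt; then 0.5 M HCl to pH 4, 0 °C, argon, dark
Reagents that add atoms: lithium hydroxide [Li+].[OH-]
Why: Saponification by acyl–oxygen cleavage of an unhindered methyl ester, which a tetrasubstituted 1,2-dioxolane should withstand because it has no hydrogen on its peroxide-bearing carbons, followed by protonation under mild conditions that spare the triene.

Compound list
1 | but-2-yn-1-ol | CC#CCO | starting material
2 | 3-chloro-2-methylprop-1-ene | C=C(C)CCl | starting material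
3 | cyclic sodium alkenylaluminate (five-membered O–Al–C3=C2–C1 chelate, two 2-methoxyethoxy groups on Al) | CC1=CCO[Al-]1(OCCOC)OCCOC.[Na+] | intermediate
4 | (2Z)-3,5-dimethylhexa-2,5-dien-1-ol | C=C(C)C/C(C)=C\CO | intermediate
5 | [(2S,3R)-3-methyl-3-(2-methylprop-2-en-1-yl)oxiran-2-yl]methanol | C=C(C)C[C@]1(C)[C@H](CO)O1 | intermediate
6 | (3R)-3,5-dimethylhex-5-ene-1,3-diol | C=C(C)C[C@@](C)(O)CCO | intermediate
7 | (3R)-3-hydroxy-3,5-dimethylhex-5-en-1-yl 4-methylbenzenesulfonate | C=C(C)C[C@@](C)(O)CCOS(=O)(=O)c1ccc(C)cc1 | intermediate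
8 | (2R)-2-methyl-2-(2-methylprop-2-en-1-yl)oxetane | C=C(C)C[C@]1(C)CCO1 | intermediate
9 | 3-methyl-3-{[(2S)-2-methyloxetan-2-yl]methyl}-1,2,4-trioxolane (epimers at the trioxolane carbon) | CC1(OCOO1)C[C@]2(C)CCO2 | intermediate
10 | 1-[(2S)-2-methyloxetan-2-yl]propan-2-one | CC(=O)C[C@]1(C)CCO1 | intermediate
11 | (5R)-5-(2-hydroxyethyl)-3,5-dimethyl-1,2-dioxolan-3-ol (epimers at C3) | CC1(O)C[C@@](C)(CCO)OO1 | intermediate
12 | (5R)-5-(2-hydroxyethyl)-3,5-dimethyl-1,2-dioxolan-3-ylium trifluoromethanesulfonate | CC1=[O+]O[C@](C)(CCO)C1.[O-]S(=O)(=O)C(F)(F)F | intermediate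
13 | (1R,5R)-1,5-dimethyl-2,6,7-trioxabicyclo[3.2.1]octane | C[C@@]12C[C@@](C)(CCO1)OO2 | intermediate
14 | allyltrimethylsilane | C=CC[Si](C)(C)C | starting material
15 | zwitterion of the 1,2-dioxolan-3-ylium ion and its tethered tetrachloro(alkoxy)titanate | CC1=[O+]O[C@](C)(CCO[Ti-](Cl)(Cl)(Cl)Cl)C1 | intermediate
16 | 2-[(3R,5R)-3,5-dimethyl-5-(prop-2-en-1-yl)-1,2-dioxolan-3-yl]ethan-1-ol | C=CC[C@]1(C)C[C@@](C)(CCO)OO1 | intermediate
17 | 8-bromooct-1-ene | C=CCCCCCCBr | starting material
18 | 1-phenyl-1H-tetrazole-5-thiol | Sc1nnnn1-c1ccccc1 | starting material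
19 | 5-(oct-7-en-1-ylsulfanyl)-1-phenyl-1H-tetrazole | C=CCCCCCCSc1nnnn1-c1ccccc1 | intermediate
20 | 5-(oct-7-en-1-ylsulfinyl)-1-phenyl-1H-tetrazole | C=CCCCCCCS(=O)c1nnnn1-c1ccccc1 | intermediate
21 | 5-(oct-7-en-1-ylsulfonyl)-1-phenyl-1H-tetrazole | C=CCCCCCCS(=O)(=O)c1nnnn1-c1ccccc1 | intermediate
22 | 2-[(3R,5R)-3,5-dimethyl-5-{9-[(1-phenyl-1H-tetrazol-5-yl)sulfonyl]non-2-en-1-yl}-1,2-dioxolan-3-yl]ethan-1-ol (E/Z mixture) | c1ccccc1-n1nnnc1S(=O)(=O)CCCCCCC=CC[C@]1(C)C[C@@](C)(CCO)OO1 | intermediate
23 | 2-[(3R,5R)-3,5-dimethyl-5-{9-[(1-phenyl-1H-tetrazol-5-yl)sulfonyl]nonyl}-1,2-dioxolan-3-yl]ethan-1-ol | c1ccccc1-n1nnnc1S(=O)(=O)CCCCCCCCC[C@]1(C)C[C@@](C)(CCO)OO1 | intermediate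
24 | 2-[(3S,5R)-3,5-dimethyl-5-{9-[(1-phenyl-1H-tetrazol-5-yl)sulfonyl]nonyl}-1,2-dioxolan-3-yl]acetaldehyde | c1ccccc1-n1nnnc1S(=O)(=O)CCCCCCCCC[C@]1(C)C[C@@](C)(CC=O)OO1 | intermediate
25 | 2-[(3S,5R)-3,5-dimethyl-5-{9-[(1-phenyl-1H-tetrazol-5-yl)sulfonyl]nonyl}-1,2-dioxolan-3-yl]acetic acid | c1ccccc1-n1nnnc1S(=O)(=O)CCCCCCCCC[C@]1(C)C[C@@](C)(CC(=O)O)OO1 | intermediate
26 | methyl 2-[(3S,5R)-3,5-dimethyl-5-{9-[(1-phenyl-1H-tetrazol-5-yl)sulfonyl]nonyl}-1,2-dioxolan-3-yl]acetate | c1ccccc1-n1nnnc1S(=O)(=O)CCCCCCCCC[C@]1(C)C[C@@](C)(CC(=O)OC)OO1 | intermediate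
27 | (2E,4E)-hepta-2,4-dienal | CC/C=C/C=C/C=O | starting material
28 | potassium salt of 26 deprotonated at the carbon next to sulfur | c1ccccc1-n1nnnc1S(=O)(=O)[CH-]CCCCCCCC[C@]1(C)C[C@@](C)(CC(=O)OC)OO1.[K+] | intermediate
29 | methyl 2-[(3S,5R)-5-[(9E,11E,13E)-hexadeca-9,11,13-trien-1-yl]-3,5-dimethyl-1,2-dioxolan-3-yl]acetate | CC/C=C/C=C/C=C/CCCCCCCC[C@]1(C)C[C@@](C)(CC(=O)OC)OO1 | intermediate
30 | lithium 2-[(3S,5R)-5-[(9E,11E,13E)-hexadeca-9,11,13-trien-1-yl]-3,5-dimethyl-1,2-dioxolan-3-yl]acetate | CC/C=C/C=C/C=C/CCCCCCCC[C@]1(C)C[C@@](C)(CC(=O)[O-])OO1.[Li+] | intermediate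
31 | 2-[(3S,5R)-5-[(9E,11E,13E)-hexadeca-9,11,13-trien-1-yl]-3,5-dimethyl-1,2-dioxolan-3-yl]acetic acid (CNP0181055.3) | CC/C=C/C=C/C=C/CCCCCCCC[C@]1(C)C[C@@](C)(CC(=O)O)OO1 | target

Total step count: 15. Longest linear sequence: 13 (steps 1 to 7, then 10 to 15); steps 8 and 9 form the side branch.

Steps most likely to fail

Step 6.
- **What may go wrong:** The tertiary oxetane carbon may partly ionise, with loss of enantiopurity. Acid may induce beta-elimination of the keto-oxetane. The ketone may be over-peroxidised before the ring closes.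
- **Fallback (known chemistry, from 8 back to 13):** Oxetane 8, which has no ketone, is opened with ethereal H2O2 and catalytic Me3SiOSO2CF3. This is the established invertive opening and gives (3S)-3-hydroperoxy-3,5-dimethylhex-5-en-1-ol F1. Both OOH and OH are masked with 2-methoxypropene and pyridinium 4-methylbenzenesulfonate, giving the bis(2-methoxypropan-2-yl) derivative F2. Ozonolysis with dimethyl sulfide work-up, to which peroxyketals are inert, gives the methyl ketone F3. Catalytic 4-methylbenzenesulfonic acid in moist CH2Cl2 removes both masks to give (4R)-4-hydroperoxy-6-hydroxy-4-methylhexan-2-one F4. F4 closes as known to dioxolanol 11, which under the same acid closes to 13.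

Step 7.
- **What may go wrong:** The ion pair may escape to a free planar cation, giving poor facial selectivity. Lewis acid may also induce heterolysis of the O–O bond.
- **Fallback (from 13 back to 26):** The alkoxide leaving group is replaced by a carboxylate that ionises more easily and pairs more tightly. RuO4, made from catalytic RuCl3 and NaIO4, oxidises the only OCH2 group of 13 to the bridged lactone (1R,5S)-1,5-dimethyl-2,6,7-trioxabicyclo[3.2.1]octan-3-one F5. F5 is an acyloxy-dioxolane of the type known to act as a peroxycarbenium precursor. Allylation with 14 and TiCl4 at −78 °C, anti to the departing carboxylate, gives 2-[(3S,5R)-3,5-dimethyl-5-(prop-2-en-1-yl)-1,2-dioxolan-3-yl]acetic acid F6. Trimethylsilyldiazomethane gives the methyl ester F7, cross metathesis with 21 gives the unsaturated sulfone ester F8, and diimide reduction gives 26. This path also makes the alcohol oxidation of step 12 unnecessary.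

Step 14.
- **What may go wrong:** Deprotonation next to the ester may compete and be followed by expulsion of the peroxide oxygen and ring opening. E selectivity with the conjugated aldehyde may erode.
- **Fallback (from 23 back to 31):** The olefination is moved ahead of the oxidation, so that no carbonyl group sits beta to the peroxide when base is present. Alcohol 23 is silylated with t-BuMe2SiCl and imidazole to the silyl ether sulfone F9. F9 is olefinated with 27 under the conditions of step 14 to the triene silyl ether F10. F10 is desilylated with (n-C4H9)4NF to the triene alcohol F11. F11 is oxidised with 2,2,6,6-tetramethylpiperidin-1-oxyl and PhI(OAc)2 in aqueous CH3CN, through the triene aldehyde F12, directly to 31. Esterification and saponification are not needed.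

Further compounds
F1 | step 6 | (3S)-3-hydroperoxy-3,5-dimethylhex-5-en-1-ol | C=C(C)C[C@@](C)(CCO)OO
F2 | step 6 | (3S)-1-[(2-methoxypropan-2-yl)oxy]-3-[(2-methoxypropan-2-yl)peroxy]-3,5-dimethylhex-5-ene | C=C(C)C[C@@](C)(CCOC(C)(C)OC)OOC(C)(C)OC
F3 | step 6 | (4R)-6-[(2-methoxypropan-2-yl)oxy]-4-[(2-methoxypropan-2-yl)peroxy]-4-methylhexan-2-one | CC(=O)C[C@@](C)(CCOC(C)(C)OC)OOC(C)(C)OC
F4 | step 6 | (4R)-4-hydroperoxy-6-hydroxy-4-methylhexan-2-one | CC(=O)C[C@@](C)(CCO)OO
F5 | step 7 | (1R,5S)-1,5-dimethyl-2,6,7-trioxabicyclo[3.2.1]octan-3-one | C[C@@]12C[C@@](C)(CC(=O)O1)OO2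
F6 | step 7 | 2-[(3S,5R)-3,5-dimethyl-5-(prop-2-en-1-yl)-1,2-dioxolan-3-yl]acetic acid | C=CC[C@]1(C)C[C@@](C)(CC(=O)O)OO1
F7 | step 7 | methyl 2-[(3S,5R)-3,5-dimethyl-5-(prop-2-en-1-yl)-1,2-dioxolan-3-yl]acetate | C=CC[C@]1(C)C[C@@](C)(CC(=O)OC)OO1
F8 | step 7 | methyl 2-[(3S,5R)-3,5-dimethyl-5-{9-[(1-phenyl-1H-tetrazol-5-yl)sulfonyl]non-2-en-1-yl}-1,2-dioxolan-3-yl]acetate (E/Z mixture) | c1ccccc1-n1nnnc1S(=O)(=O)CCCCCCC=CC[C@]1(C)C[C@@](C)(CC(=O)OC)OO1
F9 | step 14 | tert-butyldimethylsilyl ether of 23 | c1ccccc1-n1nnnc1S(=O)(=O)CCCCCCCCC[C@]1(C)C[C@@](C)(CCO[Si](C)(C)C(C)(C)C)OO1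
F10 | step 14 | tert-butyl{2-[(3R,5R)-5-[(9E,11E,13E)-hexadeca-9,11,13-trien-1-yl]-3,5-dimethyl-1,2-dioxolan-3-yl]ethoxy}dimethylsilane | CC/C=C/C=C/C=C/CCCCCCCC[C@]1(C)C[C@@](C)(CCO[Si](C)(C)C(C)(C)C)OO1
F11 | step 14 | 2-[(3R,5R)-5-[(9E,11E,13E)-hexadeca-9,11,13-trien-1-yl]-3,5-dimethyl-1,2-dioxolan-3-yl]ethan-1-ol | CC/C=C/C=C/C=C/CCCCCCCC[C@]1(C)C[C@@](C)(CCO)OO1
F12 | step 14 | 2-[(3S,5R)-5-[(9E,11E,13E)-hexadeca-9,11,13-trien-1-yl]-3,5-dimethyl-1,2-dioxolan-3-yl]acetaldehyde | CC/C=C/C=C/C=C/CCCCCCCC[C@]1(C)C[C@@](C)(CC=O)OO1
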